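**Plan**

- Retrosynthesis: the two ester C–O bonds are cut first (lutein plus two α-linolenic acids), then the C8–C9 single bond, then the C11'=C12' and C11=C12 double bonds (two Horner–Wadsworth–Emmons olefinations on the C10 trienedial), and last C9'=C10' back to α-ionone.
- Enabling feature: C8–C9 is the sp2–sp2 single bond of the nonaene that joins the C7=C8 alkene on ring A (the β ring, C5=C6) to the methyl-bearing C9 of the C9=C10 alkene, so a dienyl boronate at C8 and an alkenyl iodide at C9 can be united with retention of both geometries.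
- Forward order: ring A is made from ketoisophorone as a C11 dienyl boronate (steps 1–6); an iodo-C4 phosphonate and the dial give a C14 iodopentaenal (steps 7–10); ring B (the ε ring) is carried from (R)-α-ionone to a C15 phosphonate (steps 11–16) and joined to give the C29 octaenyl iodide (step 17); cross-coupling, desilylation and double acylation finish the route (steps 18–20).
- Stereochemistry: C3 from asymmetric transfer hydrogenation of ketoisophorone; C6' bought with (R)-α-ionone; C3' from catalyst-controlled transfer hydrogenation of the ring-B enone; alkene geometries from syn hydrometalations, E-selective olefinations and a stereoretentive coupling.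

Key step: step 18

Remark: (R)-α-ionone is taken to be purchasable in high enantiomeric purity, and the sense of induction of both transfer hydrogenations is the one expected from the aryl-ketone model with the enone C=C in the place of the aryl group.

**Route**

Step 1
Reactants: 1 ketoisophorone (2,6,6-trimethylcyclohex-2-ene-1,4-dione)
Product: 2 (S)-4-hydroxy-2,6,6-trimethylcyclohex-2-en-1-one
Conditions: RuCl[(S,S)-TsDPEN](p-cymene) (0.5 mol %), KOH (1 mol %), i-PrOH, 25 °C
Reagents that add atoms: none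
Why: Noyori asymmetric transfer hydrogenation should reduce only the unhindered C4 carbonyl (C1 is flanked by the gem-dimethyl carbon and the methyl-bearing alkene carbon), and the (S,S) catalyst should set the S carbinol, which becomes C3 of ring A.

Step 2
Reactants: 2 (S)-4-hydroxy-2,6,6-trimethylcyclohex-2-en-1-one
Product: 3 (S)-4-(tert-butyldimethylsilyloxy)-2,6,6-trimethylcyclohex-2-en-1-one
Conditions: TBSCl, imidazole, DMF, 25 °C
Reagents that add atoms: tert-butyldimethylsilyl chloride, CC(C)(C)[Si](C)(C)Cl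
Why: Standard silylation of a secondary alcohol protects the carbinol against the hydride, base and organometallic steps that follow.

Step 3
Reactants: 3 (S)-4-(tert-butyldimethylsilyloxy)-2,6,6-trimethylcyclohex-2-en-1-one
Product: 5 (R)-4-(tert-butyldimethylsilyloxy)-2,6,6-trimethylcyclohex-1-en-1-yl trifluoromethanesulfonate, via lithium enolate 4 (not isolated)
Conditions: LiBH(s-Bu)3, THF, −78 °C; then PhNTf2, −78 → 23 °C
Reagents that add atoms: N-phenylbis(trifluoromethanesulfonimide), O=S(=O)(N(c1ccccc1)S(=O)(=O)C(F)(F)F)C(F)(F)F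
Why: Conjugate reduction of the enone, whose carbonyl is too hindered for 1,2-attack, followed by O-triflation of the regiodefined enolate (reductive triflation) fixes the tetrasubstituted alkene that becomes C5=C6 of ring A.

Step 4
Reactants: 5 (R)-4-(tert-butyldimethylsilyloxy)-2,6,6-trimethylcyclohex-1-en-1-yl trifluoromethanesulfonate
Product: 6 (R)-tert-butyldimethyl{[3,5,5-trimethyl-4-(trimethylsilylethynyl)cyclohex-3-en-1-yl]oxy}silane
Conditions: HC≡CSiMe3, PdCl2(PPh3)2 (5 mol %), CuI (10 mol %), Et3N, DMF, 60 °C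
Reagents that add atoms: ethynyltrimethylsilane, C#C[Si](C)(C)C
Why: Sonogashira coupling of an alkenyl triflate tolerates the tetrasubstituted alkene because the alkynyl partner is sterically undemanding.

Step 5
Reactants: 6 (R)-tert-butyldimethyl{[3,5,5-trimethyl-4-(trimethylsilylethynyl)cyclohex-3-en-1-yl]oxy}silane
Product: 7 (R)-tert-butyl[(4-ethynyl-3,5,5-trimethylcyclohex-3-en-1-yl)oxy]dimethylsilane
Conditions: K2CO3 (cat.), MeOH, 25 °C
Reagents that add atoms: none
Why: Base-catalysed methanolysis cleaves the alkynyl C–Si bond selectively and should leave the secondary O-silyl ether intact.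

Step 6
Reactants: 7 (R)-tert-butyl[(4-ethynyl-3,5,5-trimethylcyclohex-3-en-1-yl)oxy]dimethylsilane
Product: 8 2-{(E)-2-[(R)-4-(tert-butyldimethylsilyloxy)-2,6,6-trimethylcyclohex-1-en-1-yl]ethenyl}-4,4,5,5-tetramethyl-1,3,2-dioxaborolane
Conditions: HBpin, Cp2ZrHCl (10 mol %), Et3N (10 mol %), neat, 60 °C
Reagents that add atoms: pinacolborane, [H]B1OC(C)(C)C(C)(C)O1
Why: Zirconium-catalysed hydroboration of the terminal alkyne is a syn, anti-Markovnikov addition and should give the E alkenyl boronate (C7=C8) with boron on C8.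

Step 7
Reactants: 9 but-2-yn-1-ol
Product: 11 (E)-3-iodobut-2-en-1-ol, via alkenylzirconocene 10 (not isolated)
Conditions: Cp2ZrHCl (2.3 equiv), THF, 0 → 40 °C; then I2, 0 °C
Reagents that add atoms: iodine, II
Why: Hydrozirconation is a syn addition that, with excess hydride, should equilibrate to the alkenylzirconium with the metal on the methyl-bearing carbon, and iodinolysis proceeds with retention to give the E iodide.

Step 8
Reactants: 11 (E)-3-iodobut-2-en-1-ol
Product: 12 (E)-1-bromo-3-iodobut-2-ene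
Conditions: PBr3, Et2O, 0 °C
Reagents that add atoms: phosphorus tribromide, BrP(Br)Br
Why: Bromination of a primary allylic alcohol with PBr3 is an SN2 substitution that should leave the alkenyl iodide and its geometry untouched.

Step 9
Reactants: 12 (E)-1-bromo-3-iodobut-2-ene
Product: 13 diethyl [(E)-3-iodobut-2-en-1-yl]phosphonate
Conditions: P(OEt)3, neat, 90 °C
Reagents that add atoms: triethyl phosphite, CCOP(OCC)OCC
Why: The Michaelis–Arbuzov reaction takes place at the allylic bromide only, since an alkenyl iodide does not react with a phosphite without a metal catalyst.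

Step 10
Reactants: 13 diethyl [(E)-3-iodobut-2-en-1-yl]phosphonate; 14 (2E,4E,6E)-2,7-dimethylocta-2,4,6-trienedial (3 equiv)
Product: 15 (2E,4E,6E,8E,10E)-11-iodo-2,7-dimethyldodeca-2,4,6,8,10-pentaenal
Conditions: KOt-Bu added last, THF, −30 → 0 °C, dark; excess 14 recovered
Reagents that add atoms: none
Why: Horner–Wadsworth–Emmons olefination of an allylic phosphonate with a non-enolisable enal should form C11=C12 with E geometry, and the excess of the symmetric dial holds the reaction at mono-olefination.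

Step 11
Reactants: 16 (R)-α-ionone
Product: 17 ethyl (2E,4E)-3-methyl-5-[(R)-2,6,6-trimethylcyclohex-2-en-1-yl]penta-2,4-dienoate
Conditions: (EtO)2P(O)CH2CO2Et, NaH, THF, 0 → 40 °C; the minor 2Z isomer removed by chromatography
Reagents that add atoms: triethyl phosphonoacetate, CCOC(=O)CP(=O)(OCC)OCC
Why: Horner–Wadsworth–Emmons olefination of the methyl ketone with a stabilised anion should give mainly the 2E dienoate (C9'=C10') without enolising the ketone toward the C6' stereocentre.

Step 12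
Reactants: 17 ethyl (2E,4E)-3-methyl-5-[(R)-2,6,6-trimethylcyclohex-2-en-1-yl]penta-2,4-dienoate
Product: 18 ethyl (2E,4E)-3-methyl-5-[(R)-2,6,6-trimethyl-4-oxocyclohex-2-en-1-yl]penta-2,4-dienoate
Conditions: Rh2(cap)4 (1 mol %), t-BuOOH (70% aq, 5 equiv), NaHCO3, ClCH2CH2Cl, 40 °C
Reagents that add atoms: tert-butyl hydroperoxide, CC(C)(C)OO
Why: Peroxyl-radical allylic oxidation with dirhodium caprolactamate should convert the ring allylic CH2 (C3') into the enone, because the tertiary C6'–H is shielded by the gem-dimethyl group and allylic methyl groups react more slowly.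

Step 13
Reactants: 18 ethyl (2E,4E)-3-methyl-5-[(R)-2,6,6-trimethyl-4-oxocyclohex-2-en-1-yl]penta-2,4-dienoate
Product: 19 ethyl (2E,4E)-5-[(1R,4R)-4-hydroxy-2,6,6-trimethylcyclohex-2-en-1-yl]-3-methylpenta-2,4-dienoate
Conditions: Ru[(R,R)-TsDPEN](p-cymene) (1 mol %), i-PrOH, 25 °C, no added base
Reagents that add atoms: none
Why: Noyori asymmetric transfer hydrogenation of a ring enone that has the same local environment as C4 of ketoisophorone should set the C3' carbinol as R under catalyst control, trans to the C6' side chain, and the base-free amido catalyst protects the epimerisable C6' centre.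

Step 14
Reactants: 19 ethyl (2E,4E)-5-[(1R,4R)-4-hydroxy-2,6,6-trimethylcyclohex-2-en-1-yl]-3-methylpenta-2,4-dienoate
Product: 20 ethyl (2E,4E)-5-[(1R,4R)-4-(tert-butyldimethylsilyloxy)-2,6,6-trimethylcyclohex-2-en-1-yl]-3-methylpenta-2,4-dienoate
Conditions: TBSCl, imidazole, DMF, 25 °C
Reagents that add atoms: tert-butyldimethylsilyl chloride, CC(C)(C)[Si](C)(C)Cl
Why: Standard silylation masks the allylic carbinol so that it can neither ionise nor be acylated or phosphonylated in the later steps.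

Step 15
Reactants: 20 ethyl (2E,4E)-5-[(1R,4R)-4-(tert-butyldimethylsilyloxy)-2,6,6-trimethylcyclohex-2-en-1-yl]-3-methylpenta-2,4-dienoate
Product: 21 (2E,4E)-5-[(1R,4R)-4-(tert-butyldimethylsilyloxy)-2,6,6-trimethylcyclohex-2-en-1-yl]-3-methylpenta-2,4-dien-1-ol
Conditions: i-Bu2AlH (2.2 equiv), CH2Cl2, −78 °C; aq KNaC4H4O6 work-up
Reagents that add atoms: none
Why: Hydride reduction of a conjugated ester with i-Bu2AlH is a clean 1,2-reduction to the allylic alcohol.

Step 16
Reactants: 21 (2E,4E)-5-[(1R,4R)-4-(tert-butyldimethylsilyloxy)-2,6,6-trimethylcyclohex-2-en-1-yl]-3-methylpenta-2,4-dien-1-ol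
Product: 23 diethyl {(2E,4E)-5-[(1R,4R)-4-(tert-butyldimethylsilyloxy)-2,6,6-trimethylcyclohex-2-en-1-yl]-3-methylpenta-2,4-dien-1-yl}phosphonate, via dienyl bromide 22 (not isolated)
Conditions: PBr3, pyridine, Et2O, −20 °C; then P(OEt)3, 80 °C
Reagents that add atoms: triethyl phosphite, CCOP(OCC)OCC
Why: Bromination of the primary dienyl alcohol at low temperature followed directly by a Michaelis–Arbuzov reaction should give the primary C15 phosphonate before the labile bromide can ionise.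

Step 17
Reactants: 23 diethyl {(2E,4E)-5-[(1R,4R)-4-(tert-butyldimethylsilyloxy)-2,6,6-trimethylcyclohex-2-en-1-yl]-3-methylpenta-2,4-dien-1-yl}phosphonate; 15 (2E,4E,6E,8E,10E)-11-iodo-2,7-dimethyldodeca-2,4,6,8,10-pentaenal
Product: 24 tert-butyl{[(1R,4R)-4-((1E,3E,5E,7E,9E,11E,13E,15E)-16-iodo-3,7,12-trimethylheptadeca-1,3,5,7,9,11,13,15-octaen-1-yl)-3,5,5-trimethylcyclohex-2-en-1-yl]oxy}dimethylsilane
Conditions: KOt-Bu added last, THF, −30 → 0 °C, dark
Reagents that add atoms: none
Why: Horner–Wadsworth–Emmons olefination of the C15 dienyl phosphonate at its α-carbon with the non-enolisable pentaenal should form C11'=C12' with E geometry and leave the alkenyl iodide untouched.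

Step 18
Reactants: 24 tert-butyl{[(1R,4R)-4-((1E,3E,5E,7E,9E,11E,13E,15E)-16-iodo-3,7,12-trimethylheptadeca-1,3,5,7,9,11,13,15-octaen-1-yl)-3,5,5-trimethylcyclohex-2-en-1-yl]oxy}dimethylsilane; 8 2-{(E)-2-[(R)-4-(tert-butyldimethylsilyloxy)-2,6,6-trimethylcyclohex-1-en-1-yl]ethenyl}-4,4,5,5-tetramethyl-1,3,2-dioxaborolane
Product: 25 (all-E)-(3R,3'R,6'R)-3,3'-bis(tert-butyldimethylsilyloxy)-β,ε-carotene
Conditions: Pd(OAc)2 (5 mol %), SPhos (10 mol %), K3PO4 (3 M aq), THF, 23 °C, argon, dark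
Reagents that add atoms: none
Why: Zerovalent palladium formed from Pd(OAc)2 and SPhos inserts into the C9–I bond of 24 with retention, phosphate-assisted transmetalation transfers the dienyl group of 8 from boron through its unhindered C8–H carbon, and reductive elimination forms the C8–C9 single bond. The closest known reaction type is the Suzuki–Miyaura coupling of alkenyl boronates with alkenyl iodides as used for retinoid and carotenoid polyenes. No ring is closed and no stereocentre is created; the E geometry of C7=C8 and of C9=C10 is carried in from 8 and 24 because every elementary step is stereoretentive. The step needs site selectivity for the one C(sp2)–I bond and freedom from allylic ionisation at C3' of ring B, which is secured by carrying both oxygens as silyl ethers and not as allylic carboxylates. It also needs the nonaene to stay all-E, which room temperature, exclusion of light and a fast ligand-accelerated coupling should ensure.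

Step 19
Reactants: 25 (all-E)-(3R,3'R,6'R)-3,3'-bis(tert-butyldimethylsilyloxy)-β,ε-carotene
Product: 26 lutein ((all-E)-(3R,3'R,6'R)-β,ε-carotene-3,3'-diol)
Conditions: Bu4NF, THF, 25 °C, argon, dark
Reagents that add atoms: none
Why: Fluoride-mediated desilylation is neutral to mildly basic and should free both carbinols without ionising the acid-sensitive allylic C3' position.

Step 20
Reactants: 26 lutein ((all-E)-(3R,3'R,6'R)-β,ε-carotene-3,3'-diol); 27 α-linolenic acid ((9Z,12Z,15Z)-octadeca-9,12,15-trienoic acid, 2.5 equiv)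
Product: 28 lutein di-α-linolenate (CNP0400996.1)
Conditions: DCC, DMAP (cat.), CH2Cl2, 25 °C, argon, dark
Reagents that add atoms: none
Why: Steglich esterification acylates both secondary carbinols with retention at C3 and C3' and does not touch the skipped Z-triene of the acid or the polyene.

**Compound list**

1 | ketoisophorone (2,6,6-trimethylcyclohex-2-ene-1,4-dione) | CC1=CC(=O)CC(C)(C)C1=O | starting material
2 | (S)-4-hydroxy-2,6,6-trimethylcyclohex-2-en-1-one | O[C@@H]1C=C(C)C(=O)C(C)(C)C1 | intermediate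
3 | (S)-4-(tert-butyldimethylsilyloxy)-2,6,6-trimethylcyclohex-2-en-1-one | CC(C)(C)[Si](C)(C)O[C@@H]1C=C(C)C(=O)C(C)(C)C1 | intermediate
4 | lithium (R)-4-(tert-butyldimethylsilyloxy)-2,6,6-trimethylcyclohex-1-en-1-olate | CC(C)(C)[Si](C)(C)O[C@@H]1CC(C)=C(O[Li])C(C)(C)C1 | intermediate
5 | (R)-4-(tert-butyldimethylsilyloxy)-2,6,6-trimethylcyclohex-1-en-1-yl trifluoromethanesulfonate | CC(C)(C)[Si](C)(C)O[C@@H]1CC(C)=C(OS(=O)(=O)C(F)(F)F)C(C)(C)C1 | intermediate
6 | (R)-tert-butyldimethyl{[3,5,5-trimethyl-4-(trimethylsilylethynyl)cyclohex-3-en-1-yl]oxy}silane | CC(C)(C)[Si](C)(C)O[C@@H]1CC(C)=C(C#C[Si](C)(C)C)C(C)(C)C1 | intermediate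
7 | (R)-tert-butyl[(4-ethynyl-3,5,5-trimethylcyclohex-3-en-1-yl)oxy]dimethylsilane | CC(C)(C)[Si](C)(C)O[C@@H]1CC(C)=C(C#C)C(C)(C)C1 | intermediate
8 | 2-{(E)-2-[(R)-4-(tert-butyldimethylsilyloxy)-2,6,6-trimethylcyclohex-1-en-1-yl]ethenyl}-4,4,5,5-tetramethyl-1,3,2-dioxaborolane | CC(C)(C)[Si](C)(C)O[C@@H]1CC(C)=C(/C=C/B2OC(C)(C)C(C)(C)O2)C(C)(C)C1 | intermediate
9 | but-2-yn-1-ol | CC#CCO | starting material
10 | O-zirconated (E)-alkenylzirconocene chloride (chlorozirconocene bound at C3 and at oxygen of the but-2-en-1-ol unit) | C/C(=C\CO[Zr](Cl)(C1C=CC=C1)C1C=CC=C1)[Zr](Cl)(C1C=CC=C1)C1C=CC=C1 | intermediate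
11 | (E)-3-iodobut-2-en-1-ol | C/C(I)=C\CO | intermediate
12 | (E)-1-bromo-3-iodobut-2-ene | C/C(I)=C\CBr | intermediate
13 | diethyl [(E)-3-iodobut-2-en-1-yl]phosphonate | C/C(I)=C\CP(=O)(OCC)OCC | intermediate
14 | (2E,4E,6E)-2,7-dimethylocta-2,4,6-trienedial | O=C/C(C)=C/C=C/C=C(C)/C=O | starting material
15 | (2E,4E,6E,8E,10E)-11-iodo-2,7-dimethyldodeca-2,4,6,8,10-pentaenal | I/C(C)=C/C=C/C(C)=C/C=C/C=C(C)/C=O | intermediate
16 | (R)-α-ionone ((E)-4-[(R)-2,6,6-trimethylcyclohex-2-en-1-yl]but-3-en-2-one) | CC(=O)/C=C/[C@H]1C(C)=CCCC1(C)C | starting material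
17 | ethyl (2E,4E)-3-methyl-5-[(R)-2,6,6-trimethylcyclohex-2-en-1-yl]penta-2,4-dienoate | CCOC(=O)/C=C(C)/C=C/[C@H]1C(C)=CCCC1(C)C | intermediate
18 | ethyl (2E,4E)-3-methyl-5-[(R)-2,6,6-trimethyl-4-oxocyclohex-2-en-1-yl]penta-2,4-dienoate | CCOC(=O)/C=C(C)/C=C/[C@H]1C(C)=CC(=O)CC1(C)C | intermediate
19 | ethyl (2E,4E)-5-[(1R,4R)-4-hydroxy-2,6,6-trimethylcyclohex-2-en-1-yl]-3-methylpenta-2,4-dienoate | CCOC(=O)/C=C(C)/C=C/[C@H]1C(C)=C[C@H](O)CC1(C)C | intermediate
20 | ethyl (2E,4E)-5-[(1R,4R)-4-(tert-butyldimethylsilyloxy)-2,6,6-trimethylcyclohex-2-en-1-yl]-3-methylpenta-2,4-dienoate | CCOC(=O)/C=C(C)/C=C/[C@H]1C(C)=C[C@H](O[Si](C)(C)C(C)(C)C)CC1(C)C | intermediate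
21 | (2E,4E)-5-[(1R,4R)-4-(tert-butyldimethylsilyloxy)-2,6,6-trimethylcyclohex-2-en-1-yl]-3-methylpenta-2,4-dien-1-ol | OC/C=C(C)/C=C/[C@H]1C(C)=C[C@H](O[Si](C)(C)C(C)(C)C)CC1(C)C | intermediate
22 | {[(1R,4R)-4-((1E,3E)-5-bromo-3-methylpenta-1,3-dien-1-yl)-3,5,5-trimethylcyclohex-2-en-1-yl]oxy}(tert-butyl)dimethylsilane | BrC/C=C(C)/C=C/[C@H]1C(C)=C[C@H](O[Si](C)(C)C(C)(C)C)CC1(C)C | intermediate
23 | diethyl {(2E,4E)-5-[(1R,4R)-4-(tert-butyldimethylsilyloxy)-2,6,6-trimethylcyclohex-2-en-1-yl]-3-methylpenta-2,4-dien-1-yl}phosphonate | CCOP(=O)(OCC)C/C=C(C)/C=C/[C@H]1C(C)=C[C@H](O[Si](C)(C)C(C)(C)C)CC1(C)C | intermediate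
24 | tert-butyl{[(1R,4R)-4-((1E,3E,5E,7E,9E,11E,13E,15E)-16-iodo-3,7,12-trimethylheptadeca-1,3,5,7,9,11,13,15-octaen-1-yl)-3,5,5-trimethylcyclohex-2-en-1-yl]oxy}dimethylsilane | I/C(C)=C/C=C/C(C)=C/C=C/C=C(C)/C=C/C=C(C)/C=C/[C@H]1C(C)=C[C@H](O[Si](C)(C)C(C)(C)C)CC1(C)C | intermediate
25 | (all-E)-(3R,3'R,6'R)-3,3'-bis(tert-butyldimethylsilyloxy)-β,ε-carotene | CC(C)(C)[Si](C)(C)O[C@@H]1CC(C)=C(/C=C/C(C)=C/C=C/C(C)=C/C=C/C=C(C)/C=C/C=C(C)/C=C/[C@H]2C(C)=C[C@H](O[Si](C)(C)C(C)(C)C)CC2(C)C)C(C)(C)C1 | intermediate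
26 | lutein ((all-E)-(3R,3'R,6'R)-β,ε-carotene-3,3'-diol) | O[C@@H]1CC(C)=C(/C=C/C(C)=C/C=C/C(C)=C/C=C/C=C(C)/C=C/C=C(C)/C=C/[C@H]2C(C)=C[C@H](O)CC2(C)C)C(C)(C)C1 | intermediate
27 | α-linolenic acid ((9Z,12Z,15Z)-octadeca-9,12,15-trienoic acid) | CC/C=C\C/C=C\C/C=C\CCCCCCCC(=O)O | starting material
28 | lutein di-α-linolenate, (3R,3'R,6'R) (CNP0400996.1) | CC/C=C\C/C=C\C/C=C\CCCCCCCC(=O)O[C@@H]1CC(C)=C(/C=C/C(C)=C/C=C/C(C)=C/C=C/C=C(C)/C=C/C=C(C)/C=C/[C@H]2C(C)=C[C@H](OC(=O)CCCCCCC/C=C\C/C=C\C/C=C\CC)CC2(C)C)C(C)(C)C1 | target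

**Totals and risks**

Total step count: 20. Longest linear sequence: 10 steps (steps 11–20, from (R)-α-ionone 16 to 28).

Steps most likely to fail:

Step 18. The dienyl boronate may protodeboronate under the aqueous base, and the octaenyl iodide may isomerise or decompose under light or palladium before it couples. The fallback moves the fragile union to an olefination and does the C8–C9 coupling on small, robust partners. It sets out from 8 and 11 (with 23 and 14 for the other half) and comes back at 25. Under the step-18 coupling conditions 8 and 11 should give (2E,4E)-5-[(R)-4-(tert-butyldimethylsilyloxy)-2,6,6-trimethylcyclohex-1-en-1-yl]-3-methylpenta-2,4-dien-1-ol F1. PBr3 with pyridine would convert it into the ring-A dienyl bromide F2, and triethyl phosphite into the ring-A C15 phosphonate F3. Separately, 23 and an excess of dial 14 (KOt-Bu, THF) would give the ring-B C25 hexaenal F4. Horner–Wadsworth–Emmons olefination of F4 with F3 then forms C11=C12 and returns to 25.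

Step 13. The catalyst may not override the substrate, so that hydride goes to the wrong face of the ring enone; C6' may epimerise through the dienolate; or the enone may undergo conjugate reduction. The fallback corrects the carbinol configuration by inversion; it sets out from 18 and comes back at 19. Luche reduction (NaBH4, CeCl3·7H2O, MeOH, −78 °C) would give both carbinol epimers. The trans alcohol 19 is used as such and is separated from ethyl (2E,4E)-5-[(1R,4S)-4-hydroxy-2,6,6-trimethylcyclohex-2-en-1-yl]-3-methylpenta-2,4-dienoate F5. Mitsunobu inversion of F5 (4-nitrobenzoic acid, PPh3, DIAD, THF) would give the trans 4-nitrobenzoate F6, and ethanolysis (K2CO3, EtOH) returns to 19.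

Step 12. Hydrogen abstraction may be unselective (the doubly allylic C6'–H or the chain methyl of the dienoate) and the dienoate may be over-oxidised. The fallback oxidises ring B before the chain is extended, on a substrate with an isolated side-chain alkene; it sets out from 16 and comes back at 20. Ketalisation of 16 (ethylene glycol, HC(OEt)3, p-TsOH cat.) would give 2-methyl-2-{(E)-2-[(R)-2,6,6-trimethylcyclohex-2-en-1-yl]ethenyl}-1,3-dioxolane F7. Allylic oxidation (t-BuOOH, aq NaOCl, MeCN, 0 °C) would give the ring enone ketal F8, and transfer hydrogenation as in step 13 the trans hydroxy ketal F9. Mild hydrolysis (PPTS, acetone/H2O) would give (3R,6R)-3-hydroxy-α-ionone F10, and silylation its silyl ether F11. Olefination of F11 as in step 11 returns to 20.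

Further compounds
F1 | step 18 | (2E,4E)-5-[(R)-4-(tert-butyldimethylsilyloxy)-2,6,6-trimethylcyclohex-1-en-1-yl]-3-methylpenta-2,4-dien-1-ol | CC(C)(C)[Si](C)(C)O[C@@H]1CC(C)=C(/C=C/C(C)=C/CO)C(C)(C)C1
F2 | step 18 | {[(R)-4-((1E,3E)-5-bromo-3-methylpenta-1,3-dien-1-yl)-3,5,5-trimethylcyclohex-3-en-1-yl]oxy}(tert-butyl)dimethylsilane | CC(C)(C)[Si](C)(C)O[C@@H]1CC(C)=C(/C=C/C(C)=C/CBr)C(C)(C)C1
F3 | step 18 | diethyl {(2E,4E)-5-[(R)-4-(tert-butyldimethylsilyloxy)-2,6,6-trimethylcyclohex-1-en-1-yl]-3-methylpenta-2,4-dien-1-yl}phosphonate | CC(C)(C)[Si](C)(C)O[C@@H]1CC(C)=C(/C=C/C(C)=C/CP(=O)(OCC)OCC)C(C)(C)C1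
F4 | step 18 | (2E,4E,6E,8E,10E,12E)-13-[(1R,4R)-4-(tert-butyldimethylsilyloxy)-2,6,6-trimethylcyclohex-2-en-1-yl]-2,7,11-trimethyltrideca-2,4,6,8,10,12-hexaenal | O=C/C(C)=C/C=C/C=C(C)/C=C/C=C(C)/C=C/[C@H]1C(C)=C[C@H](O[Si](C)(C)C(C)(C)C)CC1(C)C
F5 | step 13 | ethyl (2E,4E)-5-[(1R,4S)-4-hydroxy-2,6,6-trimethylcyclohex-2-en-1-yl]-3-methylpenta-2,4-dienoate | CCOC(=O)/C=C(C)/C=C/[C@H]1C(C)=C[C@@H](O)CC1(C)C
F6 | step 13 | (1R,4R)-4-[(1E,3E)-5-ethoxy-3-methyl-5-oxopenta-1,3-dien-1-yl]-3,5,5-trimethylcyclohex-2-en-1-yl 4-nitrobenzoate | CCOC(=O)/C=C(C)/C=C/[C@H]1C(C)=C[C@H](OC(=O)c2ccc(cc2)[N+](=O)[O-])CC1(C)C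
F7 | step 12 | 2-methyl-2-{(E)-2-[(R)-2,6,6-trimethylcyclohex-2-en-1-yl]ethenyl}-1,3-dioxolane | CC1(OCCO1)/C=C/[C@H]1C(C)=CCCC1(C)C
F8 | step 12 | (R)-3,5,5-trimethyl-4-[(E)-2-(2-methyl-1,3-dioxolan-2-yl)ethenyl]cyclohex-2-en-1-one | CC1(OCCO1)/C=C/[C@H]1C(C)=CC(=O)CC1(C)C
F9 | step 12 | (1R,4R)-3,5,5-trimethyl-4-[(E)-2-(2-methyl-1,3-dioxolan-2-yl)ethenyl]cyclohex-2-en-1-ol | CC1(OCCO1)/C=C/[C@H]1C(C)=C[C@H](O)CC1(C)C
F10 | step 12 | (E)-4-[(1R,4R)-4-hydroxy-2,6,6-trimethylcyclohex-2-en-1-yl]but-3-en-2-one | CC(=O)/C=C/[C@H]1C(C)=C[C@H](O)CC1(C)C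
F11 | step 12 | (E)-4-[(1R,4R)-4-(tert-butyldimethylsilyloxy)-2,6,6-trimethylcyclohex-2-en-1-yl]but-3-en-2-one | CC(=O)/C=C/[C@H]1C(C)=C[C@H](O[Si](C)(C)C(C)(C)C)CC1(C)C
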